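The target comes off a catalyst that is being eaten while it works, so you have to ask how much target the doomed part of that catalyst makes before it goes.

| flask | substrate | coupling partner | free catalyst | impurity | time | remark |
|---|---|---|---|---|---|---|
| Sunday's | 0.23 M | 0.345 M | 1.1 mM | 0.75 mM | 5.0 min | everything together at the start |
| Friday's | 0.23 M | 0.345 M (in portions, 4, over 4.0 min) | 1.1 mM | 0.75 mM | 5.0 min | first portion at the start, last at 4.0 min |
| Monday's | 0.23 M (fed, over 4.0 min) | 0.345 M | 1.1 mM | 0.75 mM | 5.0 min | all else is in the flask from the start; the feed brings no volume worth counting |
| Wednesday's | 0.23 M | 0.345 M (fed, over 4.0 min) | 1.1 mM | 0.75 mM | 5.0 min | all else is in the flask from the start; the feed brings no volume worth counting |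

    substrate + free catalyst → catalyst intermediate A (k1 = 97.1 /M/s)
    coupling partner + catalyst intermediate A ⇌ catalyst intermediate B (K2 = 1.1 /M, k2 = 7.89 /M/s)
    catalyst intermediate B → by-product + catalyst intermediate C (k3 = 231 /s)
    catalyst intermediate C ⇌ catalyst intermediate D (K4 = 3.0, k4 = 3.22 /s)
    catalyst intermediate D → free catalyst + target (k5 = 2.80 /s)
    free catalyst + impurity → spent catalyst (k6 = 312 /M/s)
    substrate + by-product → side product (k7 = 0.0379 /M/s)
    coupling partner ⇌ dormant form (K8 = 1.44, k8 = 0.00878 /s)

- the flask that comes out highest in amount of target, in percent of the substrate charged, or "all alike" when all lie within 1.5 percentage points (Sunday's / Friday's / Monday's / Wednesday's / all alike)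
- target at the end, in percent of the substrate charged, Sunday's
- target at the end, in percent of the substrate charged, Friday's
- target at the end, in percent of the substrate charged, Monday's
- target at the end, in percent of the substrate charged, Wednesday's

Free catalyst has two exits. At the start of Sunday's it enters the round 95 times for each capture by impurity, a momentary ratio of rates and not a constant. That ratio goes as [substrate] over [impurity], and each pass through the round yields one target. So, with [substrate] held fixed, [impurity] decays exponentially in target made, not in time. The scale of that decay is the burn length 0.0716 M, the target made while [impurity] falls by a factor e, taken here at charged [substrate].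

Now two ways to Sunday's yield. The half-life of coupling partner by step 8 alone, 1.3 min, is shorter than 5.0 min, so I take free partner at its equilibrium share, and one round then lasts 1.73 s. Put the whole catalyst on that clock and you get 83.0 % of the charge.

The second way splits the catalyst. Survivors, 0.350 mM, give 0.0608 M on the clock. The doomed part gives, by integrating its falling share over the decay, 0.0820 M. Together that is 62.1 %. The two part, and the first cheats: the burn length is used up in 112 s, far less than 5.0 min, yet it lets doomed catalyst work throughout.

So I commit to 62.1 % for Sunday's, knowing it runs high, since [substrate] falls. Monday's starts with no substrate, hence a burn length of nothing, and I keep the survivors' 26.4 %. For Friday's and Wednesday's I count the partner term twice, for a round of 2.62 s, which gives 53.0 %.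

The forecast names Sunday's, with 46 % for Sunday's, 40 % for Friday's, 28 % for Monday's and 39 % for Wednesday's, holding that “low substrate kills it”. Its Sunday's figure is lower than mine.

The simulation gives Sunday's: 45.8 % for Sunday's, 38.9 % for Friday's, 26.1 % for Monday's, 39.0 % for Wednesday's.

Monday's lands on the survivors' share, with impurity down to 0.804 % of its charge. For Sunday's, mean [substrate] over the first 4.0 min was 0.149 M, which shortens the burn length to 0.0463 M and my total to 49.5 %. The run without the loss of free catalyst to impurity shrinks the gap between Sunday's and Monday's from 20 percentage points to 6.7 points. Take Sunday's flask with 0.0028 M of free catalyst: the burn length gives a doomed part worth 9.70 % of the charge, while survivors on the clock reckon to 155 %, past the charge. Computed, that flask ends with substrate at 0 %, target 83.3 % and side product 16.7 %.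

Its constants are assumed; the rest is arithmetic.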